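**Retrosynthetic overview**
1. Last strategic bond: the C3–O–aryl ether, cut to 3-hydroxychromone 8 (O–H partner) and a 2,4-dihydroxyphenyl carbene equivalent (quinone diazide 11, from 4-aminoresorcinol); ring B arrives with both OH groups free.
2. The 3-OH of 8 comes from chromone 6 by nucleophilic epoxidation and epoxide-to-enol isomerisation.
3. The pyranone ring (ring C) is closed onto ring A from o-hydroxyacetophenone 4 and a one-carbon amide acetal.
4. Both prenyl groups come from a two-fold ortho C-prenylation of 2,4-dihydroxyacetophenone with two equivalents of prenyl bromide at the start; one MOM group on O-7 is the only protecting group.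
5. Ring order: ring A bought, ring C built in step 3, ring B attached in step 6, MOM removed last.

Assumption: the target SMILES contains no stereocentre (the compound is achiral), so no stereocontrol is needed; the only stereogenic intermediate (epoxide 7) is racemic, is not isolated, and loses its stereocentres in the same step.

**Step 1**
Reactants: 1 2,4-dihydroxyacetophenone; 2 prenyl bromide (1-bromo-3-methylbut-2-ene)
Product: 3 1-[2,4-dihydroxy-3,5-bis(3-methylbut-2-en-1-yl)phenyl]ethan-1-one
Conditions: NaH (2 × 1.05 equiv) and prenyl bromide (2 × 1.1 equiv in all) in two alternating portions, toluene, 0 °C → rt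
Reagents that add atoms: prenyl bromide (the second equivalent of 2), CC(C)=CCBr
Why: Two successive ortho C-alkylations of a sodium phenoxide held as a tight ion pair in a non-polar solvent (phenoxide C-prenylation), each using one equivalent of prenyl bromide, place the prenyl groups at C3 and C5, the two positions ortho to the more acidic 4-OH, because the para position carries the acetyl group.

**Step 2**
Reactants: 3 1-[2,4-dihydroxy-3,5-bis(3-methylbut-2-en-1-yl)phenyl]ethan-1-one
Product: 4 1-[2-hydroxy-4-(methoxymethoxy)-3,5-bis(3-methylbut-2-en-1-yl)phenyl]ethan-1-one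
Conditions: MOMCl (1.2 equiv), K2CO3, acetone, rt
Reagents that add atoms: chloromethyl methyl ether, COCCl
Why: Williamson-type O-alkylation (MOM protection) takes only the 4-OH, since the 2-OH is locked in a hydrogen bond to the ketone, and the acetal survives the base, peroxide and carbene steps that follow.

**Step 3**
Reactants: 4 1-[2-hydroxy-4-(methoxymethoxy)-3,5-bis(3-methylbut-2-en-1-yl)phenyl]ethan-1-one
Product: 6 7-(methoxymethoxy)-6,8-bis(3-methylbut-2-en-1-yl)-4H-chromen-4-one, via enaminone 5 (not isolated)
Conditions: Me2NCH(OMe)2 (2 equiv), toluene, 90 °C; evaporate; AcOH, 60 °C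
Reagents that add atoms: N,N-dimethylformamide dimethyl acetal, COC(OC)N(C)C
Why: Condensation of the methyl ketone with the amide acetal gives the enaminone, and acid-promoted oxa-Michael addition of the 2-OH with loss of dimethylamine (chromone annulation) closes ring C under conditions too mild to touch the prenyl or MOM groups.

**Step 4**
Reactants: 6 7-(methoxymethoxy)-6,8-bis(3-methylbut-2-en-1-yl)-4H-chromen-4-one
Product: 8 3-hydroxy-7-(methoxymethoxy)-6,8-bis(3-methylbut-2-en-1-yl)-4H-chromen-4-one, via epoxide 7 (not isolated)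
Conditions: 30% aq. H2O2, 2 M NaOH, CH2Cl2/MeOH, 0 °C; extract; TsOH·H2O (10 mol%), CH2Cl2, rt
Reagents that add atoms: hydrogen peroxide, OO
Why: Weitz–Scheffer epoxidation by hydroperoxide anion attacks only the electron-poor C2=C3 bond (the prenyl alkenes are inert to a nucleophilic oxidant), and acid then opens the racemic epoxide at C2 through the O1-stabilised oxocarbenium ion, with loss of H-3 giving the 3-hydroxychromone and erasing both stereocentres.

**Step 5**
Reactants: 9 4-aminoresorcinol hydrochloride (4-aminobenzene-1,3-diol hydrochloride)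
Product: 10 2,4-dihydroxybenzenediazonium tetrafluoroborate
Conditions: t-BuONO (1.05 equiv), 48% aq. HBF4 (2 equiv), EtOH, −10 → 0 °C; Et2O to precipitate
Reagents that add atoms: tert-butyl nitrite, CC(C)(C)ON=O; tetrafluoroboric acid, [H+].F[B-](F)(F)F
Why: Diazotisation of the protonated aminophenol in strong acid gives a diazonium salt whose ring is deactivated against C-nitrosation and self-coupling and which precipitates as the tetrafluoroborate.

**Step 6**
Reactants: 8 3-hydroxy-7-(methoxymethoxy)-6,8-bis(3-methylbut-2-en-1-yl)-4H-chromen-4-one (1.5 equiv, excess recovered); 10 2,4-dihydroxybenzenediazonium tetrafluoroborate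
Product: 12 3-(2,4-dihydroxyphenoxy)-7-(methoxymethoxy)-6,8-bis(3-methylbut-2-en-1-yl)-4H-chromen-4-one, via quinone diazide 11 (not isolated)
Conditions: 10, NaHCO3 (1.0 equiv), 4 Å MS, EtOAc, 0 °C, filtered; this solution added over 4 h to 8, Rh2(esp)2 (2 mol%), 1,2-dichloroethane, 40 °C
Reagents that add atoms: none
Why: Proposed new method: the divalent rhodium carboxylate Rh2(esp)2 (esp = α,α,α′,α′-tetramethyl-1,3-benzenedipropanoate) extrudes N2 from 11 to give an electrophilic quinoid rhodium carbene at C-1′, the enolic 3-OH of 8 (its only O–H, phenol-like in acidity) adds through oxygen to the carbene carbon, and proton transfer with re-aromatisation of ring B releases the aryl ether with the former quinone oxygen as the free 4′-OH and the 2′-OH carried through unprotected, so the C3–O bond and the whole ring B pattern arise in one event; the closest known reaction type is the rhodium-carbene O–H insertion of diazo compounds (quinone diazides included) into alcohols and phenols, which has not been shown for an enolic 3-hydroxychromone or for a hydroxy-bearing quinone diazide.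

**Step 7**
Reactants: 12 3-(2,4-dihydroxyphenoxy)-7-(methoxymethoxy)-6,8-bis(3-methylbut-2-en-1-yl)-4H-chromen-4-one
Product: 13 Eryvarin F, 3-(2,4-dihydroxyphenoxy)-7-hydroxy-6,8-bis(3-methylbut-2-en-1-yl)-4H-chromen-4-one
Conditions: 3 M aq. HCl/MeOH (1:10), 40 °C
Reagents that add atoms: none
Why: Acid-catalysed acetal methanolysis (MOM cleavage) frees the 7-OH under conditions mild enough to avoid cyclisation of the flanking prenyl groups onto it.

**Compound list**
1 | 2,4-dihydroxyacetophenone | CC(=O)c1ccc(O)cc1O | starting material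
2 | prenyl bromide (1-bromo-3-methylbut-2-ene) | CC(C)=CCBr | starting material
3 | 1-[2,4-dihydroxy-3,5-bis(3-methylbut-2-en-1-yl)phenyl]ethan-1-one | CC(=O)c1cc(CC=C(C)C)c(O)c(CC=C(C)C)c1O | intermediate
4 | 1-[2-hydroxy-4-(methoxymethoxy)-3,5-bis(3-methylbut-2-en-1-yl)phenyl]ethan-1-one | CC(=O)c1cc(CC=C(C)C)c(OCOC)c(CC=C(C)C)c1O | intermediate
5 | (E)-3-(dimethylamino)-1-[2-hydroxy-4-(methoxymethoxy)-3,5-bis(3-methylbut-2-en-1-yl)phenyl]prop-2-en-1-one (enaminone, formed in the flask) | CN(C)/C=C/C(=O)c1cc(CC=C(C)C)c(OCOC)c(CC=C(C)C)c1O | intermediate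
6 | 7-(methoxymethoxy)-6,8-bis(3-methylbut-2-en-1-yl)-4H-chromen-4-one | COCOc1c(CC=C(C)C)cc2c(=O)ccoc2c1CC=C(C)C | intermediate
7 | racemic cis-2,3-epoxy-7-(methoxymethoxy)-6,8-bis(3-methylbut-2-en-1-yl)chroman-4-one (formed in the flask; one enantiomer drawn) | COCOc1c(CC=C(C)C)cc2C(=O)[C@@H]3O[C@@H]3Oc2c1CC=C(C)C | intermediate
8 | 3-hydroxy-7-(methoxymethoxy)-6,8-bis(3-methylbut-2-en-1-yl)-4H-chromen-4-one | COCOc1c(CC=C(C)C)cc2c(=O)c(O)coc2c1CC=C(C)C | intermediate
9 | 4-aminoresorcinol hydrochloride | Nc1ccc(O)cc1O.Cl | starting material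
10 | 2,4-dihydroxybenzenediazonium tetrafluoroborate | N#[N+]c1ccc(O)cc1O.F[B-](F)(F)F | intermediate
11 | 4-diazo-3-hydroxycyclohexa-2,5-dien-1-one (quinone diazide, formed in the flask) | [N-]=[N+]=C1C=CC(=O)C=C1O | intermediate
12 | 3-(2,4-dihydroxyphenoxy)-7-(methoxymethoxy)-6,8-bis(3-methylbut-2-en-1-yl)-4H-chromen-4-one | COCOc1c(CC=C(C)C)cc2c(=O)c(Oc3ccc(O)cc3O)coc2c1CC=C(C)C | intermediate
13 | Eryvarin F | CC(C)=CCc1cc2c(=O)c(Oc3ccc(O)cc3O)coc2c(CC=C(C)C)c1O | target

**Step count**
Total: 7 steps. Longest linear sequence: 6 steps (1 → 2 → 3 → 4 → 6 → 7); step 5 is a one-step side branch.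

**Steps most likely to fail**

Step 1 (two-fold C-prenylation). O-prenylation, mono-prenylation and over-alkylation compete, so the yield of 3 may be modest. Fallback: from 1, iodination (I2, HIO3, aq. EtOH) gives 1-(2,4-dihydroxy-3,5-diiodophenyl)ethan-1-one F1. A double Stille coupling (Bu3SnCH2CH=CMe2, Pd(PPh3)4, DMF, 90 °C) then places both prenyl groups regiospecifically on the iodinated carbons and comes back to the route at 3.

Step 4 (epoxidation and isomerisation). Hydroxide can open the chromone at C2, and the acid stage must isomerise the epoxide without loosening the MOM group. Fallback: from 6, conjugate hydride reduction with LiBH(s-Bu)3 (THF, −78 °C) and trapping of the enolate in the same flask with 2-(phenylsulfonyl)-3-phenyloxaziridine gives racemic 3-hydroxy-7-(methoxymethoxy)-6,8-bis(3-methylbut-2-en-1-yl)chroman-4-one F2. Dess–Martin oxidation (CH2Cl2, rt) gives the 3,4-dione, which tautomerises to the 3-hydroxychromone, so the route is rejoined at 8.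

Step 6 (the proposed new C–O coupling). The carbene may also arylate the free phenols of the product (hence excess 8 and slow addition), attack C-2 of the enol or the prenyl alkenes, and residual diazonium may azo-couple. Fallback by known chemistry, a Chan–Lam aryl ether formation, from 8: commercial 4-bromoresorcinol is protected (MOMCl, i-Pr2NEt, CH2Cl2) to 1-bromo-2,4-bis(methoxymethoxy)benzene F3. Bromine–lithium exchange and borylation (n-BuLi, THF, −78 °C; B(OiPr)3; aqueous work-up) give [2,4-bis(methoxymethoxy)phenyl]boronic acid F4. Coupling of F4 with 8 (Cu(OAc)2, pyridine, 4 Å MS, air, CH2Cl2, rt) gives 3-[2,4-bis(methoxymethoxy)phenoxy]-7-(methoxymethoxy)-6,8-bis(3-methylbut-2-en-1-yl)-4H-chromen-4-one F5. The acid methanolysis of step 7 removes all three MOM groups and the sequence comes back to the route at 13.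

**Further compounds**
F1 | step 1 | 1-(2,4-dihydroxy-3,5-diiodophenyl)ethan-1-one | CC(=O)c1cc(I)c(O)c(I)c1O
F2 | step 4 | racemic 3-hydroxy-7-(methoxymethoxy)-6,8-bis(3-methylbut-2-en-1-yl)chroman-4-one | COCOc1c(CC=C(C)C)cc2C(=O)C(O)COc2c1CC=C(C)C
F3 | step 6 | 1-bromo-2,4-bis(methoxymethoxy)benzene | COCOc1ccc(Br)c(OCOC)c1
F4 | step 6 | [2,4-bis(methoxymethoxy)phenyl]boronic acid | COCOc1ccc(B(O)O)c(OCOC)c1
F5 | step 6 | 3-[2,4-bis(methoxymethoxy)phenoxy]-7-(methoxymethoxy)-6,8-bis(3-methylbut-2-en-1-yl)-4H-chromen-4-one | COCOc1ccc(Oc2coc3c(CC=C(C)C)c(OCOC)c(CC=C(C)C)cc3c2=O)c(OCOC)c1
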